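**Assumption (one line):** asbestinin numbering is used in names (C1–C14 = carbocyclic/oxonene skeleton, C15–C17 = CH(CH3)CH2O unit, C18 = C12‑Me, C19 = C3‑Me, C20 = C7‑Me); TBS = tert‑butyldimethylsilyl, Cb = N,N‑diisopropylcarbamoyl.

## Retrosynthetic overview

1. Oxepane (last ring): C3–O–C16 by displacement of a C16 triflate by the C3 tertiary alcohol; C11 butyrate and C12 methyl come from a C11 ketone (α‑methylenation, Luche reduction, acylation, convex‑face hydrogenation).
2. Oxonene (key ring closure): ring‑closing metathesis of a C6 vinyl / C7 isopropenyl diene held cis on a preformed tetrahydrofuran, giving (Z)‑C6=C7.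
3. Tetrahydrofuran: BF3 condensation of a 4‑hydroxy enol carbamate with acetal 20 (forms C2–O–C9 and C9–C10, releases the C11 ketone).
4. C1–C2 bond: homoaldol union of the titanated cyclohexenyl carbamate 8 with the α‑silyloxy aldehyde 17.
5. Three fragments: 8 (cyclohexene ring, organocatalytic Michael/aldol), 17 (from (R)‑lactic acid), 20. Ring order: cyclohexene → tetrahydrofuran → oxonene → oxepane.

## Route

### Fragment A: cyclohexenyl carbamate 8 (C1, C10–C17)

**Step 1**
Reactants: 1, (S)‑3‑bromo‑2‑methylpropan‑1‑ol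
Product: 2, (S)‑(3‑bromo‑2‑methylpropoxy)(tert‑butyl)dimethylsilane
Conditions: TBSCl, imidazole, CH2Cl2, 0 → 23 °C
Reagents that add atoms: TBSCl, CC(C)(C)[Si](C)(C)Cl
Why: Silyl ether formation protects the future C16 oxygen; the C15 stereocentre comes from the chiral pool and is never adjacent to a carbonyl.

**Step 2**
Reactants: 2
Product: 3, (R)‑4‑(TBSO)‑3‑methylbutanal
Conditions: Mg, THF, reflux; DMF, 0 °C; aq. NH4Cl
Reagents that add atoms: DMF, CN(C)C=O (supplies the CHO group)
Why: Grignard formylation (Bouveault) adds C1 as the aldehyde without touching C15.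

**Step 3**
Reactants: 3; 4, methyl vinyl ketone
Product: 5, (2S)‑2‑[(2R)‑1‑(TBSO)propan‑2‑yl]‑5‑oxohexanal
Conditions: (S)‑α,α‑diphenylprolinol TMS ether (10 mol %), ethyl 3,4‑dihydroxybenzoate (20 mol %), neat, 4 °C
Reagents that add atoms: none
Why: Enamine‑catalysed asymmetric Michael addition; the (S)‑catalyst blocks one enamine face, so C14 is set S under catalyst control.

**Step 4**
Reactants: 5
Product: 6, (4R)‑4‑[(2R)‑1‑(TBSO)propan‑2‑yl]cyclohex‑2‑en‑1‑one
Conditions: LiOH (0.2 equiv), iPrOH, 23 °C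
Reagents that add atoms: none
Why: Intramolecular aldol condensation (Robinson‑type closure) forms the cyclohexenone (C11=O, C10=C1); mild base limits γ‑epimerisation at C14.

**Step 5**
Reactants: 6
Product: 7, (1R,4R)‑4‑[(2R)‑1‑(TBSO)propan‑2‑yl]cyclohex‑2‑en‑1‑ol (trans)
Conditions: NaBH4, CeCl3·7H2O, MeOH, –78 °C; minor cis isomer removed by chromatography
Reagents that add atoms: none
Why: Luche 1,2‑reduction; axial hydride attack on the half‑chair with a pseudo‑equatorial C14 substituent gives the trans alcohol.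

**Step 6**
Reactants: 7
Product: 8, (1R,4R)‑4‑[(2R)‑1‑(TBSO)propan‑2‑yl]cyclohex‑2‑en‑1‑yl N,N‑diisopropylcarbamate
Conditions: NaH, THF; iPr2NCOCl, reflux
Reagents that add atoms: N,N‑diisopropylcarbamoyl chloride, CC(C)N(C(C)C)C(=O)Cl
Why: O‑carbamoylation installs the directing/activating group for α‑lithiation (Hoppe carbamate); no stereocentre is affected.

### Fragment B: aldehyde 17 (C2–C6, C19)

**Step 7**
Reactants: 9, (R)‑lactic acid; 10, pivalaldehyde
Product: 11, (2R,5R)‑2‑tert‑butyl‑5‑methyl‑1,3‑dioxolan‑4‑one (cis)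
Conditions: TsOH (cat.), pentane, reflux, Dean–Stark; recrystallise
Reagents that add atoms: none
Why: Seebach acetalisation gives the cis dioxolanone, storing the lactate chirality in the acetal centre.

**Step 8**
Reactants: 11; 12, 4‑iodobut‑1‑ene
Product: 13, (2R,5S)‑5‑(but‑3‑en‑1‑yl)‑2‑tert‑butyl‑5‑methyl‑1,3‑dioxolan‑4‑one
Conditions: LDA, THF, –78 °C; then 12, DMPU, –78 → –30 °C
Reagents that add atoms: none
Why: Enolate alkylation with self‑regeneration of the stereocentre; the electrophile enters trans to tert‑butyl, so the future C3 quaternary centre is formed with net retention.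

**Step 9**
Reactants: 13
Product: 14, (S)‑2‑methylhex‑5‑ene‑1,2‑diol
Conditions: LiAlH4, Et2O, 0 → 23 °C
Reagents that add atoms: none
Why: Hydride reduction of the dioxolanone releases the 1,2‑diol; the quaternary centre cannot epimerise.

**Step 10**
Reactants: 14
Product: 15, (S)‑1,2‑bis(TBSO)‑2‑methylhex‑5‑ene
Conditions: TBSOTf (2.5 equiv), 2,6‑lutidine, CH2Cl2, 0 → 23 °C
Reagents that add atoms: TBSOTf, CC(C)(C)[Si](C)(C)OS(=O)(=O)C(F)(F)F
Why: Exhaustive silylation; the triflate is needed to silylate the tertiary (future C3) alcohol.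

**Step 11**
Reactants: 15
Product: 16, (S)‑2‑(TBSO)‑2‑methylhex‑5‑en‑1‑ol
Conditions: HF·pyridine, pyridine, THF, 0 °C
Reagents that add atoms: none
Why: Selective desilylation; the primary TBS ether cleaves far faster than the hindered tertiary one.

**Step 12**
Reactants: 16
Product: 17, (S)‑2‑(TBSO)‑2‑methylhex‑5‑enal
Conditions: Dess–Martin periodinane, NaHCO3, CH2Cl2, 0 → 23 °C
Reagents that add atoms: none
Why: Dess–Martin oxidation gives the non‑enolisable α‑silyloxy aldehyde (C2 = CHO, C3 fixed as S).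

### Fragment C: acetal 20 (C7–C9, C20)

**Step 13**
Reactants: 18, 4,4‑dimethoxybutan‑2‑one
Product: 19, 4,4‑dimethoxy‑2‑methyl‑1‑(trimethylsilyl)butan‑2‑ol (racemic)
Conditions: Me3SiCH2MgCl, CeCl3, THF, –78 → 0 °C
Reagents that add atoms: (trimethylsilyl)methylmagnesium chloride, C[Si](C)(C)C[Mg]Cl
Why: Peterson addition with a weakly basic nucleophile avoids the E1cB loss of methanol that a basic ylide provokes in this β‑keto acetal.

**Step 14**
Reactants: 19
Product: 20, 4,4‑dimethoxy‑2‑methylbut‑1‑ene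
Conditions: KH, THF, 0 → 23 °C
Reagents that add atoms: none
Why: Base‑mediated Peterson syn‑elimination gives the 1,1‑disubstituted alkene while the acetal survives.

### Assembly

**Step 15**
Reactants: 8; 17
Product: 21, homoaldol adduct: cyclohex‑1‑enyl carbamate (enol carbamate C11=C10) carrying at C1 the (1S,2S)‑1‑hydroxy‑2‑methyl‑2‑(TBSO)hex‑5‑enyl chain (C2–OH, C3–OTBS), trans to the C14 (R)‑1‑(TBSO)propan‑2‑yl group
Conditions: sBuLi, TMEDA, Et2O, –78 °C; ClTi(OiPr)3, –78 °C; then 17, –78 → –40 °C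
Reagents that add atoms: none
Why: Hoppe homoaldol reaction: α‑lithiation with retention, Li→Ti exchange with inversion, then γ‑addition through a closed six‑membered transition state; C1–C2 forms anti to the C14 side chain, and C2 is set with the bulky quaternary aldehyde substituent turned away from C14.

**Step 16**
Reactants: 21; 20
Product: 22, cis‑fused hexahydroisobenzofuranone: C11 ketone, tetrahydrofuran C1–C2–O–C9–C10; C2 bears the (S)‑2‑(TBSO)hex‑5‑en‑2‑yl group and C9 the 2‑methylallyl group, both on the convex face (2,5‑cis); C14 side chain trans to C1–C2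
Conditions: BF3·OEt2 (3 equiv), CH2Cl2, –78 → 0 °C; aqueous work‑up
Reagents that add atoms: none
Why: Acetal exchange gives an oxocarbenium ion at C9 that is trapped by the enol carbamate (Mukaiyama/Prins‑type cyclisation); the tether enforces cis fusion at C1/C10, the C9 substituent sits pseudo‑equatorial and cis to the C2 substituent, and loss of the carbamoyl group unveils the C11 ketone.

**Step 17**
Reactants: 22
Product: 23, tricyclic ketone with the (Z)‑C6=C7 oxonene bridging C2 and C9 (C3–OTBS, C16–OTBS retained)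
Conditions: Grubbs II (15 mol %), benzene (1 mM), 80 °C
Reagents that add atoms: none
Why: Ring‑closing metathesis; the 2,5‑cis tetrahydrofuran holds both olefinic chains on one face, and the nine‑membered ring can only accommodate the Z trisubstituted alkene.

**Step 18**
Reactants: 23
Product: 24, C12‑exo‑methylene enone (C11=O, C12=CH2)
Conditions: LiHMDS, THF, –78 °C; CH2=NMe2+ I–, –78 → 23 °C; then MeI; then DBU
Reagents that add atoms: Eschenmoser's salt, C=[N+](C)C.[I-] (supplies C18)
Why: Kinetic enolisation at the less hindered C12 methylene (not the ring‑fusion C10–H) followed by Eschenmoser α‑methylenation.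

**Step 19**
Reactants: 24
Product: 25, C11 allylic alcohol (OH cis to the C10–C9 bond)
Conditions: NaBH4, CeCl3·7H2O, MeOH, –78 °C
Reagents that add atoms: none
Why: Luche 1,2‑reduction; hydride attacks axially from the convex face, anti to the C9 bridge, setting C11.

**Step 20**
Reactants: 25
Product: 26, C11 butyrate of 25
Conditions: butyric anhydride, Et3N, DMAP, CH2Cl2, 23 °C
Reagents that add atoms: butyric anhydride, CCCC(=O)OC(=O)CCC
Why: DMAP‑catalysed acylation of the only free hydroxyl; acylating first prevents Rh‑mediated allylic alcohol isomerisation in the next step.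

**Step 21**
Reactants: 26
Product: 27, 12‑methyl compound (C11–O and C12–Me cis), bis‑TBS ether
Conditions: H2 (4 atm), RhCl(PPh3)3 (15 mol %), benzene, 23 °C
Reagents that add atoms: none (H2 only)
Why: Wilkinson hydrogenation reduces the 1,1‑disubstituted alkene and leaves the trisubstituted ring alkene; H is delivered from the convex face, opposite the C9 bridge and the C11 ester, setting C12.

**Step 22**
Reactants: 27
Product: 28, diol (C3 tertiary OH, C16 primary OH)
Conditions: HF·pyridine, THF, 0 → 40 °C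
Reagents that add atoms: none
Why: Global desilylation; the butyrate, the alkene and the ethers are stable to buffered HF.

**Step 23**
Reactants: 28
Product: 29, 4‑deoxyasbestinin C
Conditions: Tf2O, 2,6‑lutidine, CH2Cl2, –78 → 0 °C
Reagents that add atoms: none
Why: Selective triflation of the primary C16 alcohol and in‑situ intramolecular Williamson etherification by the C3 tertiary hydroxyl closes the oxepane without touching any stereocentre.

## Compound list

1 | (S)‑3‑bromo‑2‑methylpropan‑1‑ol | BrC[C@@H](C)CO | starting material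
2 | (S)‑(3‑bromo‑2‑methylpropoxy)(tert‑butyl)dimethylsilane | BrC[C@@H](C)CO[Si](C)(C)C(C)(C)C | intermediate
3 | (R)‑4‑(TBSO)‑3‑methylbutanal | O=CC[C@@H](C)CO[Si](C)(C)C(C)(C)C | intermediate
4 | methyl vinyl ketone | C=CC(C)=O | starting material
5 | (2S)‑2‑[(2R)‑1‑(TBSO)propan‑2‑yl]‑5‑oxohexanal | O=C[C@@H](CCC(C)=O)[C@@H](C)CO[Si](C)(C)C(C)(C)C | intermediate
6 | (4R)‑4‑[(2R)‑1‑(TBSO)propan‑2‑yl]cyclohex‑2‑en‑1‑one | O=C1C=C[C@@H](CC1)[C@@H](C)CO[Si](C)(C)C(C)(C)C | intermediate
7 | (1R,4R)‑4‑[(2R)‑1‑(TBSO)propan‑2‑yl]cyclohex‑2‑en‑1‑ol | O[C@H]1C=C[C@@H](CC1)[C@@H](C)CO[Si](C)(C)C(C)(C)C | intermediate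
8 | (1R,4R)‑4‑[(2R)‑1‑(TBSO)propan‑2‑yl]cyclohex‑2‑en‑1‑yl N,N‑diisopropylcarbamate | CC(C)N(C(C)C)C(=O)O[C@H]1C=C[C@@H](CC1)[C@@H](C)CO[Si](C)(C)C(C)(C)C | intermediate
9 | (R)‑lactic acid | C[C@@H](O)C(=O)O | starting material
10 | pivalaldehyde | CC(C)(C)C=O | starting material
11 | (2R,5R)‑2‑tert‑butyl‑5‑methyl‑1,3‑dioxolan‑4‑one | C[C@H]1O[C@H](OC1=O)C(C)(C)C | intermediate
12 | 4‑iodobut‑1‑ene | C=CCCI | starting material
13 | (2R,5S)‑5‑(but‑3‑en‑1‑yl)‑2‑tert‑butyl‑5‑methyl‑1,3‑dioxolan‑4‑one | C=CCC[C@]1(C)O[C@H](OC1=O)C(C)(C)C | intermediate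
14 | (S)‑2‑methylhex‑5‑ene‑1,2‑diol | C=CCC[C@](C)(O)CO | intermediate
15 | (S)‑1,2‑bis(TBSO)‑2‑methylhex‑5‑ene | C=CCC[C@](C)(O[Si](C)(C)C(C)(C)C)CO[Si](C)(C)C(C)(C)C | intermediate
16 | (S)‑2‑(TBSO)‑2‑methylhex‑5‑en‑1‑ol | C=CCC[C@](C)(O[Si](C)(C)C(C)(C)C)CO | intermediate
17 | (S)‑2‑(TBSO)‑2‑methylhex‑5‑enal | C=CCC[C@](C)(O[Si](C)(C)C(C)(C)C)C=O | intermediate
18 | 4,4‑dimethoxybutan‑2‑one | CC(=O)CC(OC)OC | starting material
19 | 4,4‑dimethoxy‑2‑methyl‑1‑(trimethylsilyl)butan‑2‑ol | CC(O)(C[Si](C)(C)C)CC(OC)OC | intermediate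
20 | 4,4‑dimethoxy‑2‑methylbut‑1‑ene | C=C(C)CC(OC)OC | intermediate
21 | homoaldol adduct (enol carbamate, C2–OH) | CC(C)N(C(C)C)C(=O)OC1=C[C@H]([C@@H](CC1)[C@@H](C)CO[Si](C)(C)C(C)(C)C)[C@H](O)[C@@](C)(O[Si](C)(C)C(C)(C)C)CCC=C | intermediate
22 | cis‑fused hexahydroisobenzofuranone diene (C11 ketone) | O=C1[C@@H]2[C@H]([C@@H](CC1)[C@@H](C)CO[Si](C)(C)C(C)(C)C)[C@@H]([C@@](C)(O[Si](C)(C)C(C)(C)C)CCC=C)O[C@H]2CC(C)=C | intermediate
23 | tricyclic (Z)‑oxonene ketone | O=C1[C@@H]2[C@H]([C@@H](CC1)[C@@H](C)CO[Si](C)(C)C(C)(C)C)[C@H]3[C@@](C)(O[Si](C)(C)C(C)(C)C)CC/C=C(/C)C[C@@H]2O3 | intermediate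
24 | C12‑methylene enone | O=C1[C@@H]2[C@H]([C@@H](CC1=C)[C@@H](C)CO[Si](C)(C)C(C)(C)C)[C@H]3[C@@](C)(O[Si](C)(C)C(C)(C)C)CC/C=C(/C)C[C@@H]2O3 | intermediate
25 | C11 allylic alcohol | O[C@H]1[C@@H]2[C@H]([C@@H](CC1=C)[C@@H](C)CO[Si](C)(C)C(C)(C)C)[C@H]3[C@@](C)(O[Si](C)(C)C(C)(C)C)CC/C=C(/C)C[C@@H]2O3 | intermediate
26 | C11 butyrate, C12 methylene | CCCC(=O)O[C@H]1[C@@H]2[C@H]([C@@H](CC1=C)[C@@H](C)CO[Si](C)(C)C(C)(C)C)[C@H]3[C@@](C)(O[Si](C)(C)C(C)(C)C)CC/C=C(/C)C[C@@H]2O3 | intermediate
27 | C11 butyrate, C12 methyl, bis‑TBS ether | CCCC(=O)O[C@H]1[C@@H]2[C@H]([C@@H](C[C@H]1C)[C@@H](C)CO[Si](C)(C)C(C)(C)C)[C@H]3[C@@](C)(O[Si](C)(C)C(C)(C)C)CC/C=C(/C)C[C@@H]2O3 | intermediate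
28 | C3,C16‑diol (seco‑oxepane) | CCCC(=O)O[C@H]1[C@@H]2[C@H]([C@@H](C[C@H]1C)[C@@H](C)CO)[C@H]3[C@@](C)(O)CC/C=C(/C)C[C@@H]2O3 | intermediate
29 | 4‑deoxyasbestinin C (1S,2S,3S,9S,10R,11R,12R,14S,15R; 6Z) | CCCC(=O)O[C@H]1[C@@H]2[C@@H]3[C@@H](C[C@H]1C)[C@@H](C)CO[C@@]1(C)CC/C=C(/C)C[C@@H]2O[C@@H]31 | target

## Summary

**Total step count:** 23 (fragment A 6, fragment B 6, fragment C 2, assembly 9).

**Longest linear sequence:** 15 steps (steps 1–6 then 15–23; the lactate branch, steps 7–12 then 15–23, is equally long).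

**Three steps most likely to fail, with fallbacks:**

1. **Step 15 (homoaldol union).** The facial outcome depends on the Li→Ti exchange going with inversion, and the C1/C2 diastereoselectivity with a very hindered α‑quaternary aldehyde is the least predictable stereochemical event in the route. Fallback: abandon the allyl‑titanium union and build the C2–O–C9 ether by auxiliary‑controlled glycolate aldol chemistry, close the oxonene by RCM first, and form the cyclohexane last by an ether‑tethered intramolecular Diels–Alder reaction (diene on C9, enone dienophile on C2).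

2. **Step 17 (RCM to a nine‑membered trisubstituted alkene).** The catalyst may stall or give oligomers. Fallback: close the ring by an intramolecular B‑alkyl Suzuki–Miyaura macrocyclisation. Use a C3‑vinyl aldehyde and a (Z)‑vinyl iodide acetal as the fragments, then 9‑BBN hydroboration and Pd coupling forge C5–C6 with the Z alkene already in place.

3. **Step 21 (with step 18; C12 methyl by hydrogenation).** Face selectivity or allylic isomerisation could erode C12. Fallback: bring the C12 methyl in with fragment A (3‑methylbut‑3‑en‑2‑one instead of MVK in step 3), convert the C11 ketone after RCM into the C11=C12 alkene (enol triflate, Pd/formate reduction), and set C12 then C11 by convex‑face hydroboration followed by oxidation and hydride reduction.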